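**Plan**

- Retrosynthetic cuts, in order: O5–C6 (ring B ether); C6a–C11a (ring C, with both core stereocentres); the O11–CH2 ether that joins a ring A/E benzylic bromide to a ring D/F arylacetate. Each pyran ring goes back to prenal and an acyl resorcinol.
- Forward: the ring D/F half is made first (2,4-dihydroxyacetophenone → chromene → epoxide → (R)-chromanol → 1,2-aryl shift of the acetyl group to CH2CO2Me). The ring A/E half follows (2,4-dihydroxybenzaldehyde → chromene aldehyde → benzylic bromide). Then come ether union, diazo transfer, ring C by C–H insertion, and ring B last by Mitsunobu closure.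
- Enabling feature: the C6a–C11a bond is shared by rings B and C. Its C11a end is a C–H that is benzylic to ring A, bound to O11 and para to the ring E oxygen, and it lies 1,5 to C6a through C6b, C10a and O11. C6a can therefore be a rhodium carbene flanked by ring D and an ester carbon that later becomes C6.
- Stereochemistry: the ring F carbinol (R) comes from a Jacobsen epoxidation with the (R,R) catalyst and is kept through benzylic hydrogenolysis. C6a and C11a are set together, cis, by Rh2(S-PTTL)4. Reduction and Mitsunobu closure touch none of the three centres.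

Key step: step 14

Remark (assumption): Rh2(S-PTTL)4 is taken to induce the 11aR, cis sense here as it does for simpler 2-(benzyloxy)aryl diazoacetates. Core atoms carry pterocarpan numbers (ring A C1–C4a/C11b, ring B O5–C6–C6a–C11a, ring C O11–C11a–C6a–C6b–C10a, ring D C6b–C10a, ring E on C3/C4, ring F on C9/C10).

**Route**

Step 1
Reactants: 1 2,4-dihydroxyacetophenone; 2 3-methylbut-2-enal (prenal)
Product: 3 1-(5-hydroxy-2,2-dimethyl-2H-chromen-6-yl)ethan-1-one
Conditions: ethylenediammonium diacetate (10 mol %), xylene, 140 °C
Reagents that add atoms: none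
Why: Prenal chromenylation: amine-catalysed Knoevenagel-type attack at the resorcinol carbon between the two oxygens (the 2-OH is held in a hydrogen bond to the acetyl group), then oxa-6π electrocyclisation of the dienone through the free 4-OH, should give the angular chromene only.

Step 2
Reactants: 3 1-(5-hydroxy-2,2-dimethyl-2H-chromen-6-yl)ethan-1-one
Product: 4 6-acetyl-2,2-dimethyl-2H-chromen-5-yl pivalate
Conditions: PivCl, Et3N, DMAP (cat.), CH2Cl2, 0 °C → rt
Reagents that add atoms: pivaloyl chloride, CC(C)(C)C(Cl)=O
Why: DMAP-catalysed O-acylation of the chelated phenol; the pivalate shields the phenol from the oxidants of steps 3 and 5 and tolerates hydrogenolysis and acidic methanol.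

Step 3
Reactants: 4 6-acetyl-2,2-dimethyl-2H-chromen-5-yl pivalate
Product: 5 (3R,4R)-6-acetyl-3,4-epoxy-2,2-dimethyl-3,4-dihydro-2H-chromen-5-yl pivalate
Conditions: (R,R)-(salen)MnCl [salen = N,N′-bis(3,5-di-tert-butylsalicylidene)cyclohexane-1,2-diaminate; trivalent manganese] (5 mol %), mCPBA, N-methylmorpholine N-oxide, CH2Cl2, −78 °C
Reagents that add atoms: mCPBA, O=C(OO)c1cccc(Cl)c1
Why: Jacobsen epoxidation of a 2,2-dimethylchromene, the standard substrate class for this catalyst; the (R,R) complex should deliver oxygen to the face that gives the (3R,4R)-epoxide, which fixes the future ring F carbinol as R.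

Step 4
Reactants: 5 (3R,4R)-6-acetyl-3,4-epoxy-2,2-dimethyl-3,4-dihydro-2H-chromen-5-yl pivalate
Product: 6 (3R)-6-acetyl-3-hydroxy-2,2-dimethyl-3,4-dihydro-2H-chromen-5-yl pivalate
Conditions: H2 (1 atm), 10 % Pd/C, EtOAc, rt
Reagents that add atoms: none
Why: Catalytic hydrogenolysis cleaves only the benzylic C4–O bond of the epoxide, so the C3–O bond and its R configuration are untouched; the aryl ketone, deactivated by the para ring oxygen, and the pivalate should survive at 1 atm.

Step 5
Reactants: 6 (3R)-6-acetyl-3-hydroxy-2,2-dimethyl-3,4-dihydro-2H-chromen-5-yl pivalate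
Product: 7 methyl 2-[(3R)-3-hydroxy-2,2-dimethyl-5-(pivaloyloxy)-3,4-dihydro-2H-chromen-6-yl]acetate
Conditions: PhI(OAc)2, H2SO4, HC(OMe)3/MeOH, rt → 50 °C
Reagents that add atoms: trimethyl orthoformate, COC(OC)OC
Why: Oxidative 1,2-aryl migration of an aryl methyl ketone with a trivalent iodine reagent: the enol ether of the dimethyl ketal is attacked at CH2 by PhI(OAc)2 and the electron-rich ring (para ring F oxygen) shifts to that carbon as PhI leaves, giving the methyl arylacetate.

Step 6
Reactants: 7 methyl 2-[(3R)-3-hydroxy-2,2-dimethyl-5-(pivaloyloxy)-3,4-dihydro-2H-chromen-6-yl]acetate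
Product: 8 methyl 2-[(3R)-3,5-dihydroxy-2,2-dimethyl-3,4-dihydro-2H-chromen-6-yl]acetate
Conditions: K2CO3, MeOH, 0 °C → rt
Reagents that add atoms: none
Why: Base-catalysed methanolysis (transesterification) removes the aryl pivalate, while the methyl ester can only exchange with itself in methanol and any benzofuranone formed by lactonisation reopens to it.

Step 7
Reactants: 9 2,4-dihydroxybenzaldehyde; 2 3-methylbut-2-enal (prenal)
Product: 10 5-hydroxy-2,2-dimethyl-2H-chromene-6-carbaldehyde
Conditions: ethylenediammonium diacetate (10 mol %), xylene, 140 °C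
Reagents that add atoms: none
Why: The same prenal chromenylation as in step 1; the formyl-chelated 2-OH leaves the 4-OH and the carbon between the oxygens to form ring E in the angular sense required on ring A.

Step 8
Reactants: 10 5-hydroxy-2,2-dimethyl-2H-chromene-6-carbaldehyde
Product: 11 6-formyl-2,2-dimethyl-2H-chromen-5-yl pivalate
Conditions: PivCl, Et3N, DMAP (cat.), CH2Cl2, 0 °C → rt
Reagents that add atoms: pivaloyl chloride, CC(C)(C)C(Cl)=O
Why: DMAP-catalysed O-acylation; O5 is stored as a pivalate that will later fall in the LiAlH4 step without a separate deprotection.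

Step 9
Reactants: 11 6-formyl-2,2-dimethyl-2H-chromen-5-yl pivalate
Product: 12 6-(hydroxymethyl)-2,2-dimethyl-2H-chromen-5-yl pivalate
Conditions: NaBH4, CeCl3·7H2O, MeOH, −40 °C; aq. NH4Cl
Reagents that add atoms: none
Why: Luche reduction reduces the aldehyde within minutes at low temperature, and the weakly acidic cerium/methanol medium should keep the benzylic alkoxide from attacking the neighbouring hindered pivalate (acyl migration).

Step 10
Reactants: 12 6-(hydroxymethyl)-2,2-dimethyl-2H-chromen-5-yl pivalate
Product: 13 6-(bromomethyl)-2,2-dimethyl-2H-chromen-5-yl pivalate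
Conditions: CBr4, PPh3, CH2Cl2, 0 °C
Reagents that add atoms: carbon tetrabromide, BrC(Br)(Br)Br
Why: Appel bromination under neutral conditions (SN2 displacement of the oxyphosphonium) suits the acid-sensitive, electron-rich benzylic alcohol; the bromide is used crude at once.

Step 11
Reactants: 8 methyl 2-[(3R)-3,5-dihydroxy-2,2-dimethyl-3,4-dihydro-2H-chromen-6-yl]acetate; 13 6-(bromomethyl)-2,2-dimethyl-2H-chromen-5-yl pivalate
Product: 14 methyl 2-[(3R)-5-{[2,2-dimethyl-5-(pivaloyloxy)-2H-chromen-6-yl]methoxy}-3-hydroxy-2,2-dimethyl-3,4-dihydro-2H-chromen-6-yl]acetate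
Conditions: K2CO3, DMF, rt
Reagents that add atoms: none
Why: Williamson etherification: the phenoxide of 8, the only acidic OH, displaces the reactive para-alkoxybenzylic bromide and forms the O11–CH2 bond, while the hindered secondary alcohol does not compete under K2CO3.

Step 12
Reactants: 14 methyl 2-[(3R)-5-{[2,2-dimethyl-5-(pivaloyloxy)-2H-chromen-6-yl]methoxy}-3-hydroxy-2,2-dimethyl-3,4-dihydro-2H-chromen-6-yl]acetate
Product: 15 methyl 2-[(3R)-3-acetoxy-5-{[2,2-dimethyl-5-(pivaloyloxy)-2H-chromen-6-yl]methoxy}-2,2-dimethyl-3,4-dihydro-2H-chromen-6-yl]acetate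
Conditions: Ac2O, pyridine, DMAP (cat.), CH2Cl2, rt
Reagents that add atoms: acetic anhydride, CC(=O)OC(C)=O
Why: DMAP-catalysed acetylation masks the ring F carbinol, which would otherwise trap the rhodium carbene by O–H insertion; the acetate is later removed by LiAlH4 together with the other esters.

Step 13
Reactants: 15 methyl 2-[(3R)-3-acetoxy-5-{[2,2-dimethyl-5-(pivaloyloxy)-2H-chromen-6-yl]methoxy}-2,2-dimethyl-3,4-dihydro-2H-chromen-6-yl]acetate
Product: 16 methyl 2-[(3R)-3-acetoxy-5-{[2,2-dimethyl-5-(pivaloyloxy)-2H-chromen-6-yl]methoxy}-2,2-dimethyl-3,4-dihydro-2H-chromen-6-yl]-2-diazoacetate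
Conditions: p-ABSA, DBU, MeCN, 0 °C → rt
Reagents that add atoms: 4-acetamidobenzenesulfonyl azide (p-ABSA), CC(=O)Nc1ccc(cc1)S(=O)(=O)N=[N+]=[N-]
Why: Regitz diazo transfer: DBU deprotonates the benzylic, ester-activated CH2 and the enolate attacks the sulfonyl azide, giving the aryl diazoacetate; acetate and pivalate are inert to DBU.

Step 14
Reactants: 16 methyl 2-[(3R)-3-acetoxy-5-{[2,2-dimethyl-5-(pivaloyloxy)-2H-chromen-6-yl]methoxy}-2,2-dimethyl-3,4-dihydro-2H-chromen-6-yl]-2-diazoacetate
Product: 17 methyl cis-2,3-dihydrobenzofuran-3-carboxylate in which benzofuran C2 (= C11a, R) carries the 2,2-dimethyl-5-(pivaloyloxy)-2H-chromen-6-yl group (rings A and E), C3 (= C6a, S) carries CO2Me, and the benzo ring (ring D) is fused at C6–C7 to the (R)-3-acetoxy-2,2-dimethyl-3,4-dihydro-2H-pyran ring F (pyran oxygen on C6, pyran CH2 on C7)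
Conditions: Rh2(S-PTTL)4 (dirhodium tetrakis[N-phthaloyl-(S)-tert-leucinate], divalent rhodium; 1–2 mol %), toluene, −60 °C, slow addition of 16
Reagents that add atoms: none
Why: Rh2(S-PTTL)4 expels N2 from 16, and the resulting electrophilic donor/acceptor rhodium carbene at C6a inserts into the C11a–H bond of the O11 benzyl ether through a concerted, asynchronous three-centre transition state with hydride-transfer character, forming C6a–C11a without a free intermediate. The closest known reaction is the enantioselective intramolecular C–H insertion of methyl 2-(benzyloxy)aryl diazoacetates to cis-2-aryl-2,3-dihydrobenzofuran-3-carboxylates under N-phthaloyl amino acid dirhodium carboxylates, applied here to a more substituted member of the same class. Ring C closes as a five-membered ring by 1,5-insertion (C6a, C6b, C10a, O11, C11a), the only activated C–H within reach. C11a (R) and C6a (S as the ester, which is the 6aR arrangement of the target) arise together: the phthalimido wall of the catalyst selects one of the two diastereotopic benzylic hydrogens and one carbene face, and the compact transition state places aryl and ester cis, a kinetic result that should persist because no base is present. The step needs chemoselectivity over cyclopropanation of the ring E alkene and over carbene dimerisation; the C11a–H is activated by O11 and by the para oxygen of ring A, the alkene is cis-disubstituted, next to a quaternary carbon and out of intramolecular reach, and slow addition at low temperature keeps the diazo concentration low. Any leakage in facial control gives a diastereomer, not an enantiomer, because the ring F carbinol is already fixed, so it can be removed by chromatography.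

Step 15
Reactants: 17 methyl cis-dihydrobenzofuran-3-carboxylate (C11a R, C6a S; ring A pivalate, ring F acetate)
Product: 18 cis-triol: 2,3-dihydrobenzofuran whose C2 (= C11a, R) carries the 5-hydroxy-2,2-dimethyl-2H-chromen-6-yl group, whose C3 (= C6a, R) carries CH2OH, and whose benzo ring is fused at C6–C7 to the (R)-3-hydroxy-2,2-dimethyl-3,4-dihydro-2H-pyran ring F
Conditions: LiAlH4, THF, −20 → 0 °C; aq. potassium sodium tartrate
Reagents that add atoms: none
Why: Hydride reduction turns CO2Me into the C6 carbinol and in the same operation cleaves the aryl pivalate (freeing O5) and the acetate; low temperature should let reduction outrun epimerisation of the cis ester at C6a (the change of descriptor from S to R is a priority change only).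

Step 16
Reactants: 18 cis-triol (C11a R, C6a R, ring F carbinol R)
Product: 19 CNP0126417.1, the (6aR,11aR)-pterocarpan with a 2,2-dimethyl-2H-pyran ring E fused at C3–C4 (oxygen on C3) and an (R)-3-hydroxy-2,2-dimethyl-3,4-dihydro-2H-pyran ring F fused at C9–C10 (oxygen on C9, CH2 on C10)
Conditions: PPh3, DIAD, THF, 0 °C → rt
Reagents that add atoms: none
Why: Mitsunobu etherification: the primary C6–OH is activated as its oxyphosphonium and displaced by the O5 phenol in a 6-exo-tet closure of ring B, which the cis relation at C6a/C11a permits; the hindered secondary carbinol beside the quaternary carbon should not be activated competitively, and no stereocentre is touched.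

**Compound list**

1 | 2,4-dihydroxyacetophenone | CC(=O)c1ccc(O)cc1O | starting material
2 | 3-methylbut-2-enal (prenal) | CC(C)=CC=O | starting material
3 | 1-(5-hydroxy-2,2-dimethyl-2H-chromen-6-yl)ethan-1-one | CC(=O)c1ccc2OC(C)(C)C=Cc2c1O | intermediate
4 | 6-acetyl-2,2-dimethyl-2H-chromen-5-yl pivalate | CC(=O)c1ccc2OC(C)(C)C=Cc2c1OC(=O)C(C)(C)C | intermediate
5 | (3R,4R)-6-acetyl-3,4-epoxy-2,2-dimethyl-3,4-dihydro-2H-chromen-5-yl pivalate | CC(=O)c1ccc2OC(C)(C)[C@@H]3O[C@@H]3c2c1OC(=O)C(C)(C)C | intermediate
6 | (3R)-6-acetyl-3-hydroxy-2,2-dimethyl-3,4-dihydro-2H-chromen-5-yl pivalate | CC(=O)c1ccc2OC(C)(C)[C@H](O)Cc2c1OC(=O)C(C)(C)C | intermediate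
7 | methyl 2-[(3R)-3-hydroxy-2,2-dimethyl-5-(pivaloyloxy)-3,4-dihydro-2H-chromen-6-yl]acetate | COC(=O)Cc1ccc2OC(C)(C)[C@H](O)Cc2c1OC(=O)C(C)(C)C | intermediate
8 | methyl 2-[(3R)-3,5-dihydroxy-2,2-dimethyl-3,4-dihydro-2H-chromen-6-yl]acetate | COC(=O)Cc1ccc2OC(C)(C)[C@H](O)Cc2c1O | intermediate
9 | 2,4-dihydroxybenzaldehyde | O=Cc1ccc(O)cc1O | starting material
10 | 5-hydroxy-2,2-dimethyl-2H-chromene-6-carbaldehyde | O=Cc1ccc2OC(C)(C)C=Cc2c1O | intermediate
11 | 6-formyl-2,2-dimethyl-2H-chromen-5-yl pivalate | O=Cc1ccc2OC(C)(C)C=Cc2c1OC(=O)C(C)(C)C | intermediate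
12 | 6-(hydroxymethyl)-2,2-dimethyl-2H-chromen-5-yl pivalate | OCc1ccc2OC(C)(C)C=Cc2c1OC(=O)C(C)(C)C | intermediate
13 | 6-(bromomethyl)-2,2-dimethyl-2H-chromen-5-yl pivalate | BrCc1ccc2OC(C)(C)C=Cc2c1OC(=O)C(C)(C)C | intermediate
14 | methyl 2-[(3R)-5-{[2,2-dimethyl-5-(pivaloyloxy)-2H-chromen-6-yl]methoxy}-3-hydroxy-2,2-dimethyl-3,4-dihydro-2H-chromen-6-yl]acetate | COC(=O)Cc1ccc2OC(C)(C)[C@H](O)Cc2c1OCc1ccc2OC(C)(C)C=Cc2c1OC(=O)C(C)(C)C | intermediate
15 | methyl 2-[(3R)-3-acetoxy-5-{[2,2-dimethyl-5-(pivaloyloxy)-2H-chromen-6-yl]methoxy}-2,2-dimethyl-3,4-dihydro-2H-chromen-6-yl]acetate | COC(=O)Cc1ccc2OC(C)(C)[C@H](OC(C)=O)Cc2c1OCc1ccc2OC(C)(C)C=Cc2c1OC(=O)C(C)(C)C | intermediate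
16 | methyl 2-[(3R)-3-acetoxy-5-{[2,2-dimethyl-5-(pivaloyloxy)-2H-chromen-6-yl]methoxy}-2,2-dimethyl-3,4-dihydro-2H-chromen-6-yl]-2-diazoacetate | COC(=O)C(=[N+]=[N-])c1ccc2OC(C)(C)[C@H](OC(C)=O)Cc2c1OCc1ccc2OC(C)(C)C=Cc2c1OC(=O)C(C)(C)C | intermediate
17 | methyl cis-2-aryl-2,3-dihydrobenzofuran-3-carboxylate with rings A, C, D, E, F (C11a R, C6a S; ring A pivalate; ring F (R)-acetate) | CC1(C)C=Cc2c(ccc(c2OC(=O)C(C)(C)C)[C@@H]2Oc3c(ccc4c3C[C@@H](OC(C)=O)C(C)(C)O4)[C@@H]2C(=O)OC)O1 | intermediate
18 | cis-triol (C11a R, C6a R): free O5 phenol, C6 primary alcohol, ring F (R)-carbinol | CC1(C)C=Cc2c(ccc(c2O)[C@@H]2Oc3c(ccc4c3C[C@@H](O)C(C)(C)O4)[C@@H]2CO)O1 | intermediate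
19 | CNP0126417.1, (6aR,11aR)-pterocarpan with ring E chromene and ring F (R)-hydroxydimethylpyran | CC1(C)C=Cc2c(ccc3c2OC[C@H]2c4ccc5c(c4O[C@@H]32)C[C@@H](O)C(C)(C)O5)O1 | target

**Step count**

Total: 16 steps. Longest linear sequence: 12 steps (steps 1–6 and 11–16, from 2,4-dihydroxyacetophenone); steps 7–10 form the four-step ring A/E branch.

**Steps most likely to fail**

1. Step 14 (carbene C–H insertion). The process at risk is loss of facial and site control. O11 is flanked on ring D by C6b and the ring F methylene at C10, and the reacting C–H sits beside the ring A pivalate, so the chiral pocket may discriminate poorly. The carbene may also be diverted to intermolecular addition to the ring E alkene or to dimerisation. The fallback changes the source of absolute configuration from the catalyst to separation on the stereocentre already present. It sets out from 16, which is decomposed with the bulky achiral Rh2(O2CCPh3)4 (dirhodium tetrakis(triphenylacetate), divalent rhodium) in CH2Cl2 under high dilution, where intramolecular 1,5-insertion should dominate. The expected products are 17 and the cis-dihydrobenzofuran ester epimeric with 17 at both new centres (C11a S, C6a R) F1. These are diastereomers because of the (R)-carbinol of ring F and should separate by chromatography or crystallisation. The route is rejoined at 17.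

2. Step 5 (oxidative aryl shift). The process at risk is attack of the trivalent iodine oxidant on the electron-rich ring in place of the enol ether, or a slow migration because the ortho pivaloyloxy group twists the ketal out of conjugation, together with acid-promoted loss of the pivalate. The fallback moves the carbonyl to the chain terminus by sulfur chemistry in place of an aryl shift. It sets out from 6, which is heated with S8 and morpholine at 130 °C (Willgerodt–Kindler reaction; morpholine also removes the aryl pivalate) to give 2-[(3R)-3,5-dihydroxy-2,2-dimethyl-3,4-dihydro-2H-chromen-6-yl]-1-(morpholin-4-yl)ethane-1-thione F2. Hydrolysis with KOH in aqueous ethanol at reflux and acidification give 2-[(3R)-3,5-dihydroxy-2,2-dimethyl-3,4-dihydro-2H-chromen-6-yl]acetic acid F3 (partly as its lactone). Fischer esterification in MeOH with catalytic H2SO4 returns to the route at 8, so step 6 is no longer needed.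

3. Step 4 (benzylic hydrogenolysis). The process at risk is over-reduction: hydrogenation of the aryl ketone to the carbinol or to an ethyl group while the epoxide is being opened. The fallback accepts full hydride reduction and restores the ketone afterwards. It sets out from 5, which is treated with LiAlH4 in THF (0 °C → rt). Hydride opens the epoxide at the benzylic carbon, reduces the ketone and cleaves the pivalate, giving (3R)-6-(1-hydroxyethyl)-2,2-dimethyl-3,4-dihydro-2H-chromene-3,5-diol F4 (both carbinol epimers). MnO2 in CH2Cl2 reoxidises only the benzylic carbinol to 1-[(3R)-3,5-dihydroxy-2,2-dimethyl-3,4-dihydro-2H-chromen-6-yl]ethan-1-one F5. PivCl/Et3N/DMAP then acylates the phenol selectively over the hindered secondary alcohol and returns to the route at 6.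

**Further compounds**

F1 | step 14 | cis-dihydrobenzofuran ester epimeric with 17 at C11a and C6a (C11a S, C6a R; ring F carbinol R) | CC1(C)C=Cc2c(ccc(c2OC(=O)C(C)(C)C)[C@H]2Oc3c(ccc4c3C[C@@H](OC(C)=O)C(C)(C)O4)[C@H]2C(=O)OC)O1
F2 | step 5 | 2-[(3R)-3,5-dihydroxy-2,2-dimethyl-3,4-dihydro-2H-chromen-6-yl]-1-(morpholin-4-yl)ethane-1-thione | S=C(Cc1ccc2OC(C)(C)[C@H](O)Cc2c1O)N1CCOCC1
F3 | step 5 | 2-[(3R)-3,5-dihydroxy-2,2-dimethyl-3,4-dihydro-2H-chromen-6-yl]acetic acid | OC(=O)Cc1ccc2OC(C)(C)[C@H](O)Cc2c1O
F4 | step 4 | (3R)-6-(1-hydroxyethyl)-2,2-dimethyl-3,4-dihydro-2H-chromene-3,5-diol | CC(O)c1ccc2OC(C)(C)[C@H](O)Cc2c1O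
F5 | step 4 | 1-[(3R)-3,5-dihydroxy-2,2-dimethyl-3,4-dihydro-2H-chromen-6-yl]ethan-1-one | CC(=O)c1ccc2OC(C)(C)[C@H](O)Cc2c1O
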